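Which remedy at 8.0 d gives the summer flask the most AjDw, and how much stands there before any remedy?

the same everywhere: Aj 0.10 M
- summer: Dw 1.1 equiv; temperature 80 °C; the very flask that is asked about, followed so far
- winter: Dw 1.1 equiv; temperature 86 °C; run made earlier
- flask: Dw 1.10 equiv; temperature 80 °C; time 8.0 d

- summer (time / d: AjDw / %, Aj / %): 0.833: 39.3, 55.8; 1.67: 47.4, 45.0; 2.50: 50.7, 39.6; 3.00: 51.5, 37.4; 4.00: 52.3, 34.4; 5.00: 52.6, 32.5
- winter (time / d: AjDw / %, Aj / %): 0.833: 46.8, 45.5; 1.67: 52.4, 37.1; 2.50: 54.2, 32.7; 3.00: 54.4, 31.8; 4.00: 53.8, 29.7; 5.00: 53.5, 27.4

(each reading ± 0.3 percentage points)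

- north-east: at 8.0 d add Dw, 50.0% of the amount charged, then wait 4.0 d
- west: at 8.0 d add Aj, 50.0% of the amount charged, then wait 4.0 d
- north-west: change nothing and wait 4.0 d more
- east: at 8.0 d raise the temperature by 25 K, then wait 4.0 d

* AjDw, in percent of the Aj first charged, at 8.0 d
* the remedy with the largest gain of AjDw, or "none" below 2 percentage points (north-east / west / north-west / east / none)
* AjDw present, in percent of the Aj first charged, after west
* AjDw present, in percent of the Aj first charged, after east

- the volume of additions can be left aside
- a reading or a percentage of AjDw counts all its forms, free or not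

I took the local time constant of Aj, the time in which it falls by a factor e at its present pace. Beside it I set the Dw a plain balance allows, charge minus Aj used, in percent of the Aj charged. Both come from the summer run:

- first two readings: time constant 3.89 d, Dw by balance 60.4%
- last two readings: time constant 17.6 d, Dw by balance 43.5%

Reading down the columns, the time constant grew by a factor 4.52, more than the 1.39 by which the balance fell. If Aj is used with Dw one to one, its time constant goes as one over c_Dw. So I estimated free Dw late in the summer run at roughly 13.4% of the Aj charged, far under the balance. This is a rough reading, since the last two Aj values differ by 1.9 percentage points against a scatter of 0.3 points.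

Aj used over Dw charged gives 61.4% at the last reading. I took this as the upper end of the Dw share, the part of the charged Dw that has ended up on Aj. AjDw over Dw charged gives the lower end, 47.8%. West's dose of 50.0% of the Aj charge is larger than that estimate of free Dw. North-east's dose, 55.0% of the Aj charge, comes to 34 points at the share, but the last Aj reading, 32.5%, is lower than that, so I expected less. I therefore put north-east first.

The forecast differs. It gave 51.5% now, west as best, 66% after west and 45% after east, holding that “Adding Aj pushes the equilibrium hardest”.

The flask gave 51.3% and north-east as best, with a gain of 15 points. West lost 7.3 points, ending at 44.0%, and east ended at 41.2%.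

    Aj + Dw → AjDw (k = 0.522 L mol⁻¹ h⁻¹, Ea = 94.0 kJ mol⁻¹)
    2 Dw → Jo (k = 0.323 L mol⁻¹ h⁻¹, Ea = 79.0 kJ mol⁻¹)
    Vy ⇌ AjDw, rate k3*(cs3 - [AjDw]) while solid is left; crystals form when [AjDw] > cs3 (solubility = 5.70 mM, k = 0.425 h⁻¹)
    Aj + AjDw → AjAjDw (k = 0.199 L mol⁻¹ h⁻¹, Ea = 67.0 kJ mol⁻¹)
    (constants at 80 °C)

At 8.00 d the Dw share of this flask, with AjAjDw counted as one Dw on two Aj, was 55.6%, below the upper end of 61.4% that I took from the last reading. Free Dw, the limiting reagent, stood at 0.549% of its charge. Part of north-east's gain goes with the step to Jo: in the run without that step, the gain is 2.8 points instead of 15 points. With the other charges and the time held, the share moved with the Dw charge. The neighbour flask with 0.440 equiv of Dw reached 77.4%, and the one with 4.40 equiv reached 20.3%.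

The earlier runs and the new flask were computed with constants of no real substance; scatter was added.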